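**Retrosynthetic overview**

1. The target is the henicosa-O-methyl ether 45 after BBr3; ring H is put on the ring G C2 oxygen by CuI-catalysed arylation.
2. The strategy rests on rings C, E and G (rings lettered A to H from the 2,4,6-trihydroxyphenyl end). Each carries oxygen on five contiguous carbons: C1 ether to the preceding ring, C2 ether to the following ring, C3–C5 hydroxyls, and one hydrogen at C6. Each is cut at its C1–C2 bond back to a 4-[(Z)-2-aryloxyethenyl]-2,3,4-trimethoxycyclobutenone (Moore rearrangement), made from dimethyl squarate and a (Z)-2-aryloxyvinyllithium.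
3. Rings B, D and F come from 4-fluoro-2,6-dimethoxybenzaldehyde by SNAr and Dakin oxidation. The crowded phenol oxygen so formed is not arylated; it is turned via trichloroethylene into an ynol ether and then a vinylstannane, and enters the next ring as an enol ether.
4. The enol ether is made Z. Only the cis-configured 2-aryloxyvinyllithium is safe from anti β-elimination of aryloxide, and the geometry is lost on aromatisation.
5. Order of ring construction: A–B joined (steps 1–2), C built (3–7), D joined and E built (8–14), F joined and G built (15–21), H joined (22), deprotection (23).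

Key step: step 7

Remark: compounds 1, 2, 6, 11 and 44 are assumed to be purchased; phenols and the final polyphenol are handled under argon. Shorthand used in names:
- AB-oxy = 2,6-dimethoxy-4-(2,4,6-trimethoxyphenoxy)phenoxy
- AD-oxy = 4-[6-(AB-oxy)-2,3,4-trimethoxyphenoxy]-2,6-dimethoxyphenoxy
- AF-oxy = 4-[6-(AD-oxy)-2,3,4-trimethoxyphenoxy]-2,6-dimethoxyphenoxy

**Route**

Step 1
Reactants: 1 2,4,6-trimethoxyphenol; 2 4-fluoro-2,6-dimethoxybenzaldehyde
Product: 3 2,6-dimethoxy-4-(2,4,6-trimethoxyphenoxy)benzaldehyde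
Conditions: Cs2CO3, DMF, 110 °C, argon
Reagents that add atoms: none
Why: Nucleophilic aromatic substitution (SNAr): the para formyl group stabilises the Meisenheimer adduct, the fluorinated carbon has two unsubstituted neighbours and so accepts the di-ortho-substituted phenoxide, and fluoride should leave far faster than an ortho methoxy group.

Step 2
Reactants: 3 2,6-dimethoxy-4-(2,4,6-trimethoxyphenoxy)benzaldehyde
Product: 5 2,6-dimethoxy-4-(2,4,6-trimethoxyphenoxy)phenol, via aryl formate 4 (not isolated)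
Conditions: mCPBA (1.05 equiv), CH2Cl2, 0 °C to rt; then K2CO3 (cat.), MeOH, rt, argon
Reagents that add atoms: mCPBA (3-chloroperoxybenzoic acid), OOC(=O)c1cccc(Cl)c1
Why: Dakin-type Baeyer–Villiger oxidation: the electron-rich 2,6-dimethoxyaryl group migrates in preference to hydride, and the formate is cleaved by mild methanolysis.

Step 3
Reactants: 5 2,6-dimethoxy-4-(2,4,6-trimethoxyphenoxy)phenol; 6 trichloroethylene
Product: 7 2-{[(E)-1,2-dichloroethenyl]oxy}-1,3-dimethoxy-5-(2,4,6-trimethoxyphenoxy)benzene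
Conditions: K2CO3, DMF, 70 °C, argon
Reagents that add atoms: none
Why: Base-mediated O-dichlorovinylation: elimination to dichloroacetylene and anti addition of the phenoxide give the E 1,2-dichlorovinyl ether, and attack at a small sp carbon should be indifferent to the two ortho methoxy groups.

Step 4
Reactants: 7 2-{[(E)-1,2-dichloroethenyl]oxy}-1,3-dimethoxy-5-(2,4,6-trimethoxyphenoxy)benzene
Product: 9 2-(ethynyloxy)-1,3-dimethoxy-5-(2,4,6-trimethoxyphenoxy)benzene, via lithium acetylide 8 (not isolated)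
Conditions: n-BuLi (2.2 equiv), THF, −78 °C to −40 °C; MeOH, −78 °C
Reagents that add atoms: none
Why: Dichlorovinyl ether route to ynol ethers: vinylic lithiation, loss of LiCl to the chloroalkynyl ether and Cl/Li exchange give the lithium acetylide, which is protonated; at −78 °C ortho-lithiation of the methoxyarenes should not compete.

Step 5
Reactants: 9 2-(ethynyloxy)-1,3-dimethoxy-5-(2,4,6-trimethoxyphenoxy)benzene
Product: 10 tributyl[(Z)-2-(AB-oxy)ethenyl]stannane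
Conditions: Bu3SnH (1.0 equiv), AIBN (cat.), toluene, 65 °C, short reaction time
Reagents that add atoms: tributyltin hydride, CCCC[SnH](CCCC)CCCC
Why: Radical hydrostannylation: the stannyl radical adds to the terminal carbon to give the oxygen-stabilised α-aryloxyvinyl radical, and hydrogen transfer anti to tin should give the kinetic Z β-stannyl enol ether as with alkoxyacetylenes; the tin hydride is kept limiting so that stannyl radicals do not equilibrate the geometry.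

Step 6
Reactants: 10 tributyl[(Z)-2-(AB-oxy)ethenyl]stannane; 11 dimethyl squarate
Product: 14 2,3,4-trimethoxy-4-[(Z)-2-(AB-oxy)ethenyl]cyclobut-2-en-1-one (racemic), via vinyllithium 12 (not isolated), via lithium alkoxide 13 (not isolated)
Conditions: n-BuLi (1.0 equiv), THF, −78 °C; transferred into 11, THF, −78 °C; MeOTf, −78 °C to 0 °C
Reagents that add atoms: methyl triflate, COS(=O)(=O)C(F)(F)F
Why: Tin–lithium exchange with retention gives the Z vinyllithium, whose cis lithium and aryloxy groups cannot undergo anti β-elimination; 1,2-addition to one squarate carbonyl and O-methylation of the tertiary alkoxide in the same flask follow, and the new quaternary C4 centre forms as a racemate without control because it is destroyed in step 7.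

Step 7
Reactants: 14 2,3,4-trimethoxy-4-[(Z)-2-(AB-oxy)ethenyl]cyclobut-2-en-1-one (racemic)
Product: 17 6-(AB-oxy)-2,3,4-trimethoxyphenol (rings A–C), via dienylketene 15 (not isolated), via cyclohexadienone 16 (not isolated)
Conditions: toluene (degassed), 110 °C, base-washed glassware, argon
Reagents that add atoms: none
Why: Heating breaks the C1–C4 bond of the cyclobutenone by conrotatory 4π electrocyclic opening to dienylketene 15; the ketene carbon then bonds to the aryloxy-bearing vinyl carbon in a thermal disrotatory 6π electrocyclisation, which closes ring C as a six-membered ring through its C1–C2 bond, and dienone 16 enolises to the phenol. This is the Moore rearrangement of squarate-derived 4-alkenyl-4-alkoxycyclobutenones, and closure onto an oxygen-bearing sp2 carbon has its parallel in the benzofuran-forming rearrangement of 4-(3-furyl)cyclobutenones. The selectivity required is torquoselectivity: the 4-methoxy donor rotates outward, which turns the alkenyl arm inward, cis to the ketene, where it can close; a ketene formed with the arm outward cannot cyclise and should revert to the cyclobutenone. Regiochemistry is fixed by connectivity: the former carbonyl carbon becomes the only free hydroxyl (ring C C2), flanked by the new aryl ether at C1 and the methoxy groups at C3–C5, and the 4-methoxy group holds the product at the phenol level so that no quinone forms. No stereocentre survives, since the C4 centre of 14, the Z enol ether geometry and the transient C6 centre of 16 are all lost on aromatisation. The Z aryloxy group lies on the inside of the closing terminus, which should be tolerated because the ketene end is sp-hybridised and unhindered.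

Step 8
Reactants: 17 6-(AB-oxy)-2,3,4-trimethoxyphenol; 2 4-fluoro-2,6-dimethoxybenzaldehyde
Product: 18 4-[6-(AB-oxy)-2,3,4-trimethoxyphenoxy]-2,6-dimethoxybenzaldehyde (rings A–D)
Conditions: Cs2CO3, DMF, 110 °C, argon
Reagents that add atoms: none
Why: SNAr as in step 1: the ring C phenoxide is crowded, but the electrophilic carbon para to the formyl group is flanked only by hydrogens.

Step 9
Reactants: 18 4-[6-(AB-oxy)-2,3,4-trimethoxyphenoxy]-2,6-dimethoxybenzaldehyde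
Product: 20 4-[6-(AB-oxy)-2,3,4-trimethoxyphenoxy]-2,6-dimethoxyphenol (AD-OH), via aryl formate 19 (not isolated)
Conditions: mCPBA (1.05 equiv), CH2Cl2, 0 °C to rt; then K2CO3 (cat.), MeOH, rt, argon
Reagents that add atoms: mCPBA (3-chloroperoxybenzoic acid), OOC(=O)c1cccc(Cl)c1
Why: Dakin-type Baeyer–Villiger oxidation as in step 2; one equivalent of peracid at 0 °C should react with the aldehyde before any of the electron-rich rings.

Step 10
Reactants: 20 4-[6-(AB-oxy)-2,3,4-trimethoxyphenoxy]-2,6-dimethoxyphenol; 6 trichloroethylene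
Product: 21 (E)-1,2-dichloroethenyl ether of 20, (AD-oxy)C(Cl)=CHCl
Conditions: K2CO3, DMF, 70 °C, argon
Reagents that add atoms: none
Why: O-dichlorovinylation by elimination to dichloroacetylene and anti addition of the phenoxide, as in step 3.

Step 11
Reactants: 21 (E)-1,2-dichloroethenyl ether of 20
Product: 23 (AD-oxy)ethyne, via lithium acetylide 22 (not isolated)
Conditions: n-BuLi (2.2 equiv), THF, −78 °C to −40 °C; MeOH, −78 °C
Reagents that add atoms: none
Why: Dichlorovinyl ether to ynol ether conversion by lithiation, elimination, Cl/Li exchange and protonation, as in step 4.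

Step 12
Reactants: 23 (AD-oxy)ethyne
Product: 24 tributyl[(Z)-2-(AD-oxy)ethenyl]stannane
Conditions: Bu3SnH (1.0 equiv), AIBN (cat.), toluene, 65 °C, short reaction time
Reagents that add atoms: tributyltin hydride, CCCC[SnH](CCCC)CCCC
Why: Radical hydrostannylation with kinetic anti addition, expected to give the Z β-stannyl enol ether as in step 5.

Step 13
Reactants: 24 tributyl[(Z)-2-(AD-oxy)ethenyl]stannane; 11 dimethyl squarate
Product: 27 2,3,4-trimethoxy-4-[(Z)-2-(AD-oxy)ethenyl]cyclobut-2-en-1-one (racemic), via vinyllithium 25 (not isolated), via lithium alkoxide 26 (not isolated)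
Conditions: n-BuLi (1.0 equiv), THF, −78 °C; transferred into 11, THF, −78 °C; MeOTf, −78 °C to 0 °C
Reagents that add atoms: methyl triflate, COS(=O)(=O)C(F)(F)F
Why: Tin–lithium exchange, 1,2-addition to the squarate and O-methylation in the same flask as in step 6; the C4 centre is formed racemic and is removed in step 14.

Step 14
Reactants: 27 2,3,4-trimethoxy-4-[(Z)-2-(AD-oxy)ethenyl]cyclobut-2-en-1-one (racemic)
Product: 30 6-(AD-oxy)-2,3,4-trimethoxyphenol (rings A–E), via dienylketene 28 (not isolated), via cyclohexadienone 29 (not isolated)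
Conditions: toluene (degassed), 110 °C, base-washed glassware, argon
Reagents that add atoms: none
Why: Moore rearrangement as in step 7: conrotatory 4π opening with the methoxy group outward, 6π closure of the ring E C1–C2 bond and enolisation give the phenol with only the ring E C2 hydroxyl free.

Step 15
Reactants: 30 6-(AD-oxy)-2,3,4-trimethoxyphenol; 2 4-fluoro-2,6-dimethoxybenzaldehyde
Product: 31 4-[6-(AD-oxy)-2,3,4-trimethoxyphenoxy]-2,6-dimethoxybenzaldehyde (rings A–F)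
Conditions: Cs2CO3, DMF, 110 °C, argon
Reagents that add atoms: none
Why: SNAr at the fluorinated carbon para to the formyl group, as in steps 1 and 8.

Step 16
Reactants: 31 4-[6-(AD-oxy)-2,3,4-trimethoxyphenoxy]-2,6-dimethoxybenzaldehyde
Product: 33 4-[6-(AD-oxy)-2,3,4-trimethoxyphenoxy]-2,6-dimethoxyphenol (AF-OH), via aryl formate 32 (not isolated)
Conditions: mCPBA (1.05 equiv), CH2Cl2, 0 °C to rt; then K2CO3 (cat.), MeOH, rt, argon
Reagents that add atoms: mCPBA (3-chloroperoxybenzoic acid), OOC(=O)c1cccc(Cl)c1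
Why: Dakin-type Baeyer–Villiger oxidation with aryl migration and formate methanolysis, as in steps 2 and 9.

Step 17
Reactants: 33 4-[6-(AD-oxy)-2,3,4-trimethoxyphenoxy]-2,6-dimethoxyphenol; 6 trichloroethylene
Product: 34 (E)-1,2-dichloroethenyl ether of 33, (AF-oxy)C(Cl)=CHCl
Conditions: K2CO3, DMF, 70 °C, argon
Reagents that add atoms: none
Why: O-dichlorovinylation via dichloroacetylene and anti addition of the phenoxide, as in steps 3 and 10.

Step 18
Reactants: 34 (E)-1,2-dichloroethenyl ether of 33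
Product: 36 (AF-oxy)ethyne, via lithium acetylide 35 (not isolated)
Conditions: n-BuLi (2.2 equiv), THF, −78 °C to −40 °C; MeOH, −78 °C
Reagents that add atoms: none
Why: Dichlorovinyl ether to ynol ether conversion as in steps 4 and 11.

Step 19
Reactants: 36 (AF-oxy)ethyne
Product: 37 tributyl[(Z)-2-(AF-oxy)ethenyl]stannane
Conditions: Bu3SnH (1.0 equiv), AIBN (cat.), toluene, 65 °C, short reaction time
Reagents that add atoms: tributyltin hydride, CCCC[SnH](CCCC)CCCC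
Why: Radical hydrostannylation with kinetic anti addition to the Z β-stannyl enol ether, as in steps 5 and 12.

Step 20
Reactants: 37 tributyl[(Z)-2-(AF-oxy)ethenyl]stannane; 11 dimethyl squarate
Product: 40 2,3,4-trimethoxy-4-[(Z)-2-(AF-oxy)ethenyl]cyclobut-2-en-1-one (racemic), via vinyllithium 38 (not isolated), via lithium alkoxide 39 (not isolated)
Conditions: n-BuLi (1.0 equiv), THF, −78 °C; transferred into 11, THF, −78 °C; MeOTf, −78 °C to 0 °C
Reagents that add atoms: methyl triflate, COS(=O)(=O)C(F)(F)F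
Why: Tin–lithium exchange, squarate 1,2-addition and O-methylation as in steps 6 and 13; the racemic C4 centre is removed in step 21.

Step 21
Reactants: 40 2,3,4-trimethoxy-4-[(Z)-2-(AF-oxy)ethenyl]cyclobut-2-en-1-one (racemic)
Product: 43 6-(AF-oxy)-2,3,4-trimethoxyphenol (rings A–G), via dienylketene 41 (not isolated), via cyclohexadienone 42 (not isolated)
Conditions: toluene (degassed), 110 °C, base-washed glassware, argon
Reagents that add atoms: none
Why: Moore rearrangement as in steps 7 and 14, closing ring G through its C1–C2 bond and leaving only the ring G C2 hydroxyl free.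

Step 22
Reactants: 43 6-(AF-oxy)-2,3,4-trimethoxyphenol; 44 5-iodo-1,2,3-trimethoxybenzene
Product: 45 1-(AF-oxy)-3,4,5-trimethoxy-2-(3,4,5-trimethoxyphenoxy)benzene (henicosa-O-methyl ether of the target)
Conditions: CuI (10 mol %), picolinic acid (20 mol %), K3PO4, DMSO, 90 °C, argon
Reagents that add atoms: none
Why: Ullmann-type CuI-catalysed diaryl ether coupling: the picolinate-ligated copper system couples ortho-disubstituted phenols, and the iodide has no ortho substituent.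

Step 23
Reactants: 45 henicosa-O-methyl ether of the target
Product: 46 target CNP0206369.0
Conditions: BBr3 (large excess), CH2Cl2, −78 °C to rt; H2O, 0 °C; argon
Reagents that add atoms: none
Why: Lewis acid cleavage of aryl methyl ethers by BBr3 (bromide attacks the methyl group of the boron-complexed ether), which leaves the diaryl ether bonds intact because they offer no sp3 carbon for attack.

**Compound list**

1 | 2,4,6-trimethoxyphenol | COc1cc(OC)c(O)c(OC)c1 | starting material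
2 | 4-fluoro-2,6-dimethoxybenzaldehyde | COc1cc(F)cc(OC)c1C=O | starting material
3 | 2,6-dimethoxy-4-(2,4,6-trimethoxyphenoxy)benzaldehyde | COc1cc(OC)cc(OC)c1Oc1cc(OC)c(C=O)c(OC)c1 | intermediate
4 | 2,6-dimethoxy-4-(2,4,6-trimethoxyphenoxy)phenyl formate | COc1cc(OC)cc(OC)c1Oc1cc(OC)c(OC=O)c(OC)c1 | intermediate
5 | 2,6-dimethoxy-4-(2,4,6-trimethoxyphenoxy)phenol (AB-OH) | COc1cc(OC)cc(OC)c1Oc1cc(OC)c(O)c(OC)c1 | intermediate
6 | trichloroethylene | ClC=C(Cl)Cl | starting material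
7 | 2-{[(E)-1,2-dichloroethenyl]oxy}-1,3-dimethoxy-5-(2,4,6-trimethoxyphenoxy)benzene | COc1cc(OC)cc(OC)c1Oc1cc(OC)c(O/C(Cl)=C\Cl)c(OC)c1 | intermediate
8 | lithium (AB-oxy)acetylide | COc1cc(OC)cc(OC)c1Oc1cc(OC)c(OC#C[Li])c(OC)c1 | intermediate
9 | 2-(ethynyloxy)-1,3-dimethoxy-5-(2,4,6-trimethoxyphenoxy)benzene, (AB-oxy)ethyne | COc1cc(OC)cc(OC)c1Oc1cc(OC)c(OC#C)c(OC)c1 | intermediate
10 | tributyl[(Z)-2-(AB-oxy)ethenyl]stannane | COc1cc(OC)cc(OC)c1Oc1cc(OC)c(O/C=C\[Sn](CCCC)(CCCC)CCCC)c(OC)c1 | intermediate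
11 | dimethyl squarate (3,4-dimethoxycyclobut-3-ene-1,2-dione) | COC1=C(OC)C(=O)C1=O | starting material
12 | (Z)-2-(AB-oxy)ethenyllithium | COc1cc(OC)cc(OC)c1Oc1cc(OC)c(O/C=C\[Li])c(OC)c1 | intermediate
13 | lithium 2,3-dimethoxy-4-oxo-1-[(Z)-2-(AB-oxy)ethenyl]cyclobut-2-en-1-olate (racemic) | COc1cc(OC)cc(OC)c1Oc1cc(OC)c(O/C=C\C2(O[Li])C(OC)=C(OC)C2=O)c(OC)c1 | intermediate
14 | 2,3,4-trimethoxy-4-[(Z)-2-(AB-oxy)ethenyl]cyclobut-2-en-1-one (racemic) | COc1cc(OC)cc(OC)c1Oc1cc(OC)c(O/C=C\C2(OC)C(OC)=C(OC)C2=O)c(OC)c1 | intermediate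
15 | (3Z,5Z)-6-(AB-oxy)-2,3,4-trimethoxyhexa-1,3,5-trien-1-one (dienylketene) | COc1cc(OC)cc(OC)c1Oc1cc(OC)c(O/C=C\C(OC)=C(OC)/C(OC)=C=O)c(OC)c1 | intermediate
16 | 6-(AB-oxy)-2,3,4-trimethoxycyclohexa-2,4-dien-1-one (racemic) | COc1cc(OC)cc(OC)c1Oc1cc(OC)c(OC2C=C(OC)C(OC)=C(OC)C2=O)c(OC)c1 | intermediate
17 | 6-(AB-oxy)-2,3,4-trimethoxyphenol (rings A–C) | COc1cc(OC)cc(OC)c1Oc1cc(OC)c(Oc2cc(OC)c(OC)c(OC)c2O)c(OC)c1 | intermediate
18 | 4-[6-(AB-oxy)-2,3,4-trimethoxyphenoxy]-2,6-dimethoxybenzaldehyde (rings A–D) | COc1cc(OC)cc(OC)c1Oc1cc(OC)c(Oc2cc(OC)c(OC)c(OC)c2Oc2cc(OC)c(C=O)c(OC)c2)c(OC)c1 | intermediate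
19 | 4-[6-(AB-oxy)-2,3,4-trimethoxyphenoxy]-2,6-dimethoxyphenyl formate | COc1cc(OC)cc(OC)c1Oc1cc(OC)c(Oc2cc(OC)c(OC)c(OC)c2Oc2cc(OC)c(OC=O)c(OC)c2)c(OC)c1 | intermediate
20 | 4-[6-(AB-oxy)-2,3,4-trimethoxyphenoxy]-2,6-dimethoxyphenol (AD-OH) | COc1cc(OC)cc(OC)c1Oc1cc(OC)c(Oc2cc(OC)c(OC)c(OC)c2Oc2cc(OC)c(O)c(OC)c2)c(OC)c1 | intermediate
21 | (E)-1,2-dichloroethenyl ether of 20, (AD-oxy)C(Cl)=CHCl | COc1cc(OC)cc(OC)c1Oc1cc(OC)c(Oc2cc(OC)c(OC)c(OC)c2Oc2cc(OC)c(O/C(Cl)=C\Cl)c(OC)c2)c(OC)c1 | intermediate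
22 | lithium (AD-oxy)acetylide | COc1cc(OC)cc(OC)c1Oc1cc(OC)c(Oc2cc(OC)c(OC)c(OC)c2Oc2cc(OC)c(OC#C[Li])c(OC)c2)c(OC)c1 | intermediate
23 | (AD-oxy)ethyne | COc1cc(OC)cc(OC)c1Oc1cc(OC)c(Oc2cc(OC)c(OC)c(OC)c2Oc2cc(OC)c(OC#C)c(OC)c2)c(OC)c1 | intermediate
24 | tributyl[(Z)-2-(AD-oxy)ethenyl]stannane | COc1cc(OC)cc(OC)c1Oc1cc(OC)c(Oc2cc(OC)c(OC)c(OC)c2Oc2cc(OC)c(O/C=C\[Sn](CCCC)(CCCC)CCCC)c(OC)c2)c(OC)c1 | intermediate
25 | (Z)-2-(AD-oxy)ethenyllithium | COc1cc(OC)cc(OC)c1Oc1cc(OC)c(Oc2cc(OC)c(OC)c(OC)c2Oc2cc(OC)c(O/C=C\[Li])c(OC)c2)c(OC)c1 | intermediate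
26 | lithium 2,3-dimethoxy-4-oxo-1-[(Z)-2-(AD-oxy)ethenyl]cyclobut-2-en-1-olate (racemic) | COc1cc(OC)cc(OC)c1Oc1cc(OC)c(Oc2cc(OC)c(OC)c(OC)c2Oc2cc(OC)c(O/C=C\C3(O[Li])C(OC)=C(OC)C3=O)c(OC)c2)c(OC)c1 | intermediate
27 | 2,3,4-trimethoxy-4-[(Z)-2-(AD-oxy)ethenyl]cyclobut-2-en-1-one (racemic) | COc1cc(OC)cc(OC)c1Oc1cc(OC)c(Oc2cc(OC)c(OC)c(OC)c2Oc2cc(OC)c(O/C=C\C3(OC)C(OC)=C(OC)C3=O)c(OC)c2)c(OC)c1 | intermediate
28 | (3Z,5Z)-6-(AD-oxy)-2,3,4-trimethoxyhexa-1,3,5-trien-1-one (dienylketene) | COc1cc(OC)cc(OC)c1Oc1cc(OC)c(Oc2cc(OC)c(OC)c(OC)c2Oc2cc(OC)c(O/C=C\C(OC)=C(OC)/C(OC)=C=O)c(OC)c2)c(OC)c1 | intermediate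
29 | 6-(AD-oxy)-2,3,4-trimethoxycyclohexa-2,4-dien-1-one (racemic) | COc1cc(OC)cc(OC)c1Oc1cc(OC)c(Oc2cc(OC)c(OC)c(OC)c2Oc2cc(OC)c(OC3C=C(OC)C(OC)=C(OC)C3=O)c(OC)c2)c(OC)c1 | intermediate
30 | 6-(AD-oxy)-2,3,4-trimethoxyphenol (rings A–E) | COc1cc(OC)cc(OC)c1Oc1cc(OC)c(Oc2cc(OC)c(OC)c(OC)c2Oc2cc(OC)c(Oc3cc(OC)c(OC)c(OC)c3O)c(OC)c2)c(OC)c1 | intermediate
31 | 4-[6-(AD-oxy)-2,3,4-trimethoxyphenoxy]-2,6-dimethoxybenzaldehyde (rings A–F) | COc1cc(OC)cc(OC)c1Oc1cc(OC)c(Oc2cc(OC)c(OC)c(OC)c2Oc2cc(OC)c(Oc3cc(OC)c(OC)c(OC)c3Oc3cc(OC)c(C=O)c(OC)c3)c(OC)c2)c(OC)c1 | intermediate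
32 | 4-[6-(AD-oxy)-2,3,4-trimethoxyphenoxy]-2,6-dimethoxyphenyl formate | COc1cc(OC)cc(OC)c1Oc1cc(OC)c(Oc2cc(OC)c(OC)c(OC)c2Oc2cc(OC)c(Oc3cc(OC)c(OC)c(OC)c3Oc3cc(OC)c(OC=O)c(OC)c3)c(OC)c2)c(OC)c1 | intermediate
33 | 4-[6-(AD-oxy)-2,3,4-trimethoxyphenoxy]-2,6-dimethoxyphenol (AF-OH) | COc1cc(OC)cc(OC)c1Oc1cc(OC)c(Oc2cc(OC)c(OC)c(OC)c2Oc2cc(OC)c(Oc3cc(OC)c(OC)c(OC)c3Oc3cc(OC)c(O)c(OC)c3)c(OC)c2)c(OC)c1 | intermediate
34 | (E)-1,2-dichloroethenyl ether of 33, (AF-oxy)C(Cl)=CHCl | COc1cc(OC)cc(OC)c1Oc1cc(OC)c(Oc2cc(OC)c(OC)c(OC)c2Oc2cc(OC)c(Oc3cc(OC)c(OC)c(OC)c3Oc3cc(OC)c(O/C(Cl)=C\Cl)c(OC)c3)c(OC)c2)c(OC)c1 | intermediate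
35 | lithium (AF-oxy)acetylide | COc1cc(OC)cc(OC)c1Oc1cc(OC)c(Oc2cc(OC)c(OC)c(OC)c2Oc2cc(OC)c(Oc3cc(OC)c(OC)c(OC)c3Oc3cc(OC)c(OC#C[Li])c(OC)c3)c(OC)c2)c(OC)c1 | intermediate
36 | (AF-oxy)ethyne | COc1cc(OC)cc(OC)c1Oc1cc(OC)c(Oc2cc(OC)c(OC)c(OC)c2Oc2cc(OC)c(Oc3cc(OC)c(OC)c(OC)c3Oc3cc(OC)c(OC#C)c(OC)c3)c(OC)c2)c(OC)c1 | intermediate
37 | tributyl[(Z)-2-(AF-oxy)ethenyl]stannane | COc1cc(OC)cc(OC)c1Oc1cc(OC)c(Oc2cc(OC)c(OC)c(OC)c2Oc2cc(OC)c(Oc3cc(OC)c(OC)c(OC)c3Oc3cc(OC)c(O/C=C\[Sn](CCCC)(CCCC)CCCC)c(OC)c3)c(OC)c2)c(OC)c1 | intermediate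
38 | (Z)-2-(AF-oxy)ethenyllithium | COc1cc(OC)cc(OC)c1Oc1cc(OC)c(Oc2cc(OC)c(OC)c(OC)c2Oc2cc(OC)c(Oc3cc(OC)c(OC)c(OC)c3Oc3cc(OC)c(O/C=C\[Li])c(OC)c3)c(OC)c2)c(OC)c1 | intermediate
39 | lithium 2,3-dimethoxy-4-oxo-1-[(Z)-2-(AF-oxy)ethenyl]cyclobut-2-en-1-olate (racemic) | COc1cc(OC)cc(OC)c1Oc1cc(OC)c(Oc2cc(OC)c(OC)c(OC)c2Oc2cc(OC)c(Oc3cc(OC)c(OC)c(OC)c3Oc3cc(OC)c(O/C=C\C4(O[Li])C(OC)=C(OC)C4=O)c(OC)c3)c(OC)c2)c(OC)c1 | intermediate
40 | 2,3,4-trimethoxy-4-[(Z)-2-(AF-oxy)ethenyl]cyclobut-2-en-1-one (racemic) | COc1cc(OC)cc(OC)c1Oc1cc(OC)c(Oc2cc(OC)c(OC)c(OC)c2Oc2cc(OC)c(Oc3cc(OC)c(OC)c(OC)c3Oc3cc(OC)c(O/C=C\C4(OC)C(OC)=C(OC)C4=O)c(OC)c3)c(OC)c2)c(OC)c1 | intermediate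
41 | (3Z,5Z)-6-(AF-oxy)-2,3,4-trimethoxyhexa-1,3,5-trien-1-one (dienylketene) | COc1cc(OC)cc(OC)c1Oc1cc(OC)c(Oc2cc(OC)c(OC)c(OC)c2Oc2cc(OC)c(Oc3cc(OC)c(OC)c(OC)c3Oc3cc(OC)c(O/C=C\C(OC)=C(OC)/C(OC)=C=O)c(OC)c3)c(OC)c2)c(OC)c1 | intermediate
42 | 6-(AF-oxy)-2,3,4-trimethoxycyclohexa-2,4-dien-1-one (racemic) | COc1cc(OC)cc(OC)c1Oc1cc(OC)c(Oc2cc(OC)c(OC)c(OC)c2Oc2cc(OC)c(Oc3cc(OC)c(OC)c(OC)c3Oc3cc(OC)c(OC4C=C(OC)C(OC)=C(OC)C4=O)c(OC)c3)c(OC)c2)c(OC)c1 | intermediate
43 | 6-(AF-oxy)-2,3,4-trimethoxyphenol (rings A–G) | COc1cc(OC)cc(OC)c1Oc1cc(OC)c(Oc2cc(OC)c(OC)c(OC)c2Oc2cc(OC)c(Oc3cc(OC)c(OC)c(OC)c3Oc3cc(OC)c(Oc4cc(OC)c(OC)c(OC)c4O)c(OC)c3)c(OC)c2)c(OC)c1 | intermediate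
44 | 5-iodo-1,2,3-trimethoxybenzene | COc1cc(I)cc(OC)c1OC | starting material
45 | 1-(AF-oxy)-3,4,5-trimethoxy-2-(3,4,5-trimethoxyphenoxy)benzene (henicosa-O-methyl ether of the target, rings A–H) | COc1cc(OC)cc(OC)c1Oc1cc(OC)c(Oc2cc(OC)c(OC)c(OC)c2Oc2cc(OC)c(Oc3cc(OC)c(OC)c(OC)c3Oc3cc(OC)c(Oc4cc(OC)c(OC)c(OC)c4Oc4cc(OC)c(OC)c(OC)c4)c(OC)c3)c(OC)c2)c(OC)c1 | intermediate
46 | CNP0206369.0, the octameric phlorotannin with all 21 hydroxyls free | Oc1cc(O)c(Oc2cc(O)c(Oc3cc(O)c(O)c(O)c3Oc3cc(O)c(Oc4cc(O)c(O)c(O)c4Oc4cc(O)c(Oc5cc(O)c(O)c(O)c5Oc5cc(O)c(O)c(O)c5)c(O)c4)c(O)c3)c(O)c2)c(O)c1 | target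

**Count and risks**

Total step count: 23. Longest linear sequence: 23 steps (1 to 46); compounds 2, 6, 11 and 44 enter as purchased.

Steps most likely to fail:

1. Step 7 (and its repeats, steps 14 and 21). The 6π closure may be slow because the Z aryloxy group sits on the inside of the closing terminus, so that the dienylketene is consumed by dimerisation or by traces of water, or the acid-sensitive enol ether is hydrolysed before ring opening. The fallback sets out from phenol 5 and comes back at phenol 17, and builds the ring B–ring C ether by copper catalysis in place of the rearrangement. Commercial 2,3,4-trimethoxyphenol is iodinated ortho to the hydroxyl (NIS, MeCN, 0 °C) to 6-iodo-2,3,4-trimethoxyphenol F1. This is benzylated (benzyl bromide, K2CO3, DMF) to 2-(benzyloxy)-1-iodo-3,4,5-trimethoxybenzene F2. F2 is coupled with 5 (CuI, picolinic acid, K3PO4, DMSO, 100 °C) to 2-(benzyloxy)-1-(AB-oxy)-3,4,5-trimethoxybenzene F3, and hydrogenolysis (H2, Pd/C, EtOAc) gives 17.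

2. Step 5 (and its repeats, steps 12 and 19). The kinetic Z adduct may be isomerised by reversible stannyl radical addition, or the terminal ynol ether may polymerise on warming; an E-configured lithium reagent would then fragment by anti β-elimination in the following step. The fallback sets out from dichlorovinyl ether 7 and comes back at stannane 10, and fixes the geometry by a syn hydrometalation. Acetylide 8 is generated as in step 4 but trapped with Bu3SnCl to give tributyl[(AB-oxy)ethynyl]stannane F4. Hydrozirconation with Cp2Zr(H)Cl (THF, rt) adds hydrogen and zirconium syn, zirconium to the tin-bearing carbon, to give [(Z)-2-(AB-oxy)-1-(tributylstannyl)ethenyl]zirconocene chloride F5. Protonolysis with water, with retention, should give 10 as the single Z isomer.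

3. Step 23. Cleavage of the 21 methyl ethers may stop short, and the pyrogallol-type rings may oxidise in air while the free polyphenol is isolated. The fallback sets out from 45 and comes back at 46 through a derivative that can be purified. After the BBr3 treatment and quench, the crude polyphenol is acetylated (Ac2O, pyridine, rt) to the henicosaacetate F6, which is chromatographed on silica so that under-cleaved material can be separated and resubmitted. Acid-catalysed methanolysis (HCl, MeOH, 40 °C, argon) then releases 46 without exposure to base.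

**Further compounds**

F1 | step 7 | 6-iodo-2,3,4-trimethoxyphenol | COc1cc(I)c(O)c(OC)c1OC
F2 | step 7 | 2-(benzyloxy)-1-iodo-3,4,5-trimethoxybenzene | COc1cc(I)c(OCc2ccccc2)c(OC)c1OC
F3 | step 7 | 2-(benzyloxy)-1-(AB-oxy)-3,4,5-trimethoxybenzene (benzyl ether of 17) | COc1cc(OC)cc(OC)c1Oc1cc(OC)c(Oc2cc(OC)c(OC)c(OC)c2OCc2ccccc2)c(OC)c1
F4 | step 5 | tributyl[(AB-oxy)ethynyl]stannane | COc1cc(OC)cc(OC)c1Oc1cc(OC)c(OC#C[Sn](CCCC)(CCCC)CCCC)c(OC)c1
F5 | step 5 | [(Z)-2-(AB-oxy)-1-(tributylstannyl)ethenyl]zirconocene chloride, Cp2Zr(Cl)-alkenyl (cyclopentadienyl rings drawn sigma-bonded) | COc1cc(OC)cc(OC)c1Oc1cc(OC)c(O/C=C(\[Sn](CCCC)(CCCC)CCCC)[Zr](Cl)(C2C=CC=C2)C2C=CC=C2)c(OC)c1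
F6 | step 23 | henicosaacetate of 46 (all 21 hydroxyls as acetates) | CC(=O)Oc1cc(OC(C)=O)cc(OC(C)=O)c1Oc1cc(OC(C)=O)c(Oc2cc(OC(C)=O)c(OC(C)=O)c(OC(C)=O)c2Oc2cc(OC(C)=O)c(Oc3cc(OC(C)=O)c(OC(C)=O)c(OC(C)=O)c3Oc3cc(OC(C)=O)c(Oc4cc(OC(C)=O)c(OC(C)=O)c(OC(C)=O)c4Oc4cc(OC(C)=O)c(OC(C)=O)c(OC(C)=O)c4)c(OC(C)=O)c3)c(OC(C)=O)c2)c(OC(C)=O)c1
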